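In a closed flask the free catalyst and its two intermediates add up to the catalyst charged, here 0.00800 M, so I counted what that fixed sum had to do.

    starting material + free catalyst ⇌ catalyst intermediate A (K1 = 2.3 M⁻¹, k1 = 1.7 M⁻¹ min⁻¹, Ea1 = 45.0 kJ mol⁻¹, ΔH1 = −36.0 kJ mol⁻¹)
    coupling partner + catalyst intermediate A → free catalyst + target (k2 = 1.4 M⁻¹ min⁻¹, Ea2 = 58.0 kJ mol⁻¹)
    second substrate + free catalyst ⇌ catalyst intermediate B (K3 = 0.53 M⁻¹, k3 = 17 M⁻¹ min⁻¹, Ea3 = 48.0 kJ mol⁻¹, ΔH3 = −34.0 kJ mol⁻¹)
    coupling partner + catalyst intermediate B → free catalyst + second product (k4 = 2.5 M⁻¹ min⁻¹, Ea4 = 44.0 kJ mol⁻¹)
    target → over-reaction product (k5 = 0.011 min⁻¹, Ea5 = 97.0 kJ mol⁻¹)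
    (constants at 25 °C)

| setting | east | north-east | south-west | north |
|---|---|---|---|---|
| starting material | 0.80 M | 0.80 M | 0.80 M | 0.80 M |
| second substrate | 1.00 equiv | 1.00 equiv | 1.00 equiv | 1.00 equiv |
| coupling partner | 0.900 equiv | 0.900 equiv | 0.900 equiv | 0.900 equiv |
| free catalyst | 1 mol% | 1 mol% | 1 mol% | 1 mol% |
| temperature | −35 °C | 5 °C | −15 °C | 25 °C |
| time | 15 h | 15 h | 15 h | 15 h |

- at 25 °C the constants are as listed, elsewhere as the activation energies and enthalpies make them

- the flask with the highest amount of target, in percent of the starting material charged ("all alike" if they lie within 1.5 percentage points) (east / north-east / south-west / north / all alike)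
- final target, as a percentage of the starting material charged, in east
- final target, as a percentage of the starting material charged, in north-east
- final target, as a percentage of the starting material charged, in south-west
- final target, as a percentage of the starting material charged, in north

Each turnover consumes one coupling partner, the limiting reagent at 0.900 equiv, so its 0.720 M asked 90.0 turnovers per catalyst. I began with north, where the listed constants hold. With all catalyst sitting as intermediate A and the partner held at its charge, those turnovers reckoned to 89.3 min in north.

But in north the catalyst was shared out. Setting formation equal to loss for each intermediate at the opening gave 0.778 of intermediate A and 0.401 of intermediate B per free catalyst, and both forms turn over. The opening pace in north was therefore 0.691 min⁻¹ per catalyst. The required turnovers divided by this pace gave the turnover time 130 min, which is also the pseudo-first-order life of the coupling partner while these shares hold.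

The shares drift as the coupling partner and the substrates fall. Taking the partner as gone and, as a simplification, holding the substrates at their charges, the equilibrium shares gave a late turnover time of 112 min. That was a modest change, and both figures stayed longer than the target's own life of 90.9 min.

That order mattered in north. Since the target's life there was shorter than the turnover time, I expected the target late in the run to follow the remaining partner. After 15 h, or 6.92 turnover times, my estimate left 0.0993 % of the partner in north. Balancing target made against target lost, with the opening shares, then gave 0.108 % of the starting material. This figure hung on an exponential: with the late turnover time, the estimate of partner remaining came to 0.0329 %. I trusted the smallness of the answer and little more.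

For east I stretched the turnover time by step 4's factor of 88, which gave 190 h, far longer than the run. By this estimate about 7.59 % of the partner would be used in east, while the target would lose 0.0518 % of itself. The objection was that step 2 has a higher activation energy than step 4 and the shares shift in the cold, so this stretch was rough, but the turnover time still lay far beyond the run. East looked too slow to turn over and north too hot to keep the target, so I expected the most target in north-east or south-west. My reckoning did not choose between them.

The forecast did. It named north-east, with 1 % in east, 25.6 % in north-east, 9.1 % in south-west and 0.16 % in north, a north figure above mine. Its ground for north began “Partner is gone within hours”.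

The simulation gave north-east as the best flask, with 24.7 % there, 1.00 % in east, 8.97 % in south-west and 0.165 % in north. At 15.0 h, north held 0.164 % of its own charge of coupling partner beside target at 0.165 % of the starting material charged. A neighbour of north charged with 2.5 mol% of free catalyst needed 36.0 turnovers per catalyst, so its turnover time came to 52.1 min, shorter than the target's life of 90.9 min. That neighbour ended with 0 % of its coupling partner and 0.00712 % of target.

Its constants were set for the occasion.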